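The numbers in the tables were generated by integration for an exercise, and the scatter is random.

The sample from this flask is taken at 4.0 min and not later: in the eta run, with the substrate down to 3% at 40.0 s, target and crystals both read lower by 80.0 s.

- eta: substrate 18 mM; gas phase 6.4 mM (held); run made earlier
- flask: substrate 35 mM; gas phase 6.4 mM (held); time 4.0 min

eta run (percent of the substrate charged)

| time / s | target / % | crystals / % | substrate / % |
|---|---|---|---|
| 10.0 | 42 | 39 | 29 |
| 20.0 | 63 | 55 | 14 |
| 40.0 | 66 | 65 | 3 |
| 80.0 | 63 | 57 | 0 |

(standard deviation of a reading: 2 percentage points)

- what is said of target includes crystals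
- crystals is a solid; its amount is given per volume of the solution
- the numbers in the tables scatter by 2 percentage points (one standard deviation)
- at the start none of the gas phase is in solution

* how much target and crystals together there is at 4.0 min, in percent of the substrate charged
* concentration of dissolved gas in solution at 4.0 min, in percent of saturation

My reckoning replaces that late stretch of the curve by its mean slope, averaging the drops of the two columns, which carry a scatter of about 2 percentage points:

mean drop in eta = 5.5 points

eta slope = 0.0825 min⁻¹

While crystals stand, dissolved target is taken as steady, which makes the loss a fixed amount per minute (pseudo-zero-order), so that, with the gas phase held at the same level as in eta, its fraction of the charge is reckoned to scale inversely with the charge: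

drain = 0.0424 min⁻¹

This drain, the fraction of the charge lost per minute, is reckoned to take away 17.0% by 4.0 min. Taken from the eta reading of 66% at 40.0 s, with that reading assumed to hold for this flask too, my reckoning leaves 49.0%, which differs from the forecast's 60% (range 48% to 70%), given with dissolved gas at 95% (range 78% to 100%): “Better crystal protection could help slightly, while slow drain could hurt.”

The flask gives 44.7% at 4.0 min, with dissolved gas at 99.7% of saturation.

    gas phase ⇌ dissolved gas, rate k1*(csat - [dissolved gas]) (kL = 3.00 s⁻¹)
    substrate + dissolved gas → target (k = 14.0 M⁻¹ s⁻¹)
    dissolved gas + target → over-reacted product (k = 3.20 M⁻¹ s⁻¹)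
    dissolved gas ⇌ dormant form (K = 6.60, k = 0.00740 s⁻¹)
    crystals ⇌ target, rate k5*(cs5 - [target]) while solid is left; crystals form when [target] > cs5 (solubility = 1.10 mM, k = 2.30 s⁻¹)
    2 substrate → self-condensation product (k = 1.70 M⁻¹ s⁻¹)

Over-reacted product in this flask stands at 15.6% at 4.0 min, against the 17.0% reckoned from the drain. A neighbouring flask charged with 140 mM of substrate, the same amount per minute being a drain of 0.0106 min⁻¹, is reckoned to lose 4.24% by 4.0 min, and its over-reacted product stands at 3.99%.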